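The leftover caught my eye first: the beta flask still held 28.4% of its starting material at 5.00 h, against 28.5% at 2.50 h, while product read 69.9% and then 69.8%.

| flask | starting material | solid reagent | free catalyst | remark | time |
|---|---|---|---|---|---|
| beta | 0.83 M | 0.581 M | 15 mM | the very flask that is asked about, followed so far |  |
| theta | 0.83 M | 0.87 M | 15 mM | run made earlier |  |
| flask | 0.83 M | 0.581 M | 15 mM |  | 5.0 h |

- beta (time / h: product / %, starting material / %): 0.417: 15.0, 84.2; 1.33: 50.6, 47.3; 2.50: 69.9, 28.5; 4.00: 69.3, 28.1; 5.00: 69.8, 28.4
- theta (time / h: product / %, starting material / %): 0.417: 14.7, 84.3; 0.833: 31.7, 66.9; 1.33: 49.9, 47.6; 2.50: 86.2, 11.4; 5.00: 98.3, 0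

(readings scatter by 0.5 percentage points)

- south-east: at 5.0 h add starting material, 50.0% of the amount charged, then wait 5.0 h
- north-east: at 5.0 h take out 90% of the by-product then present, then wait 5.0 h
- south: at 5.0 h add free catalyst, 100% of the amount charged, then wait 5.0 h
- west: change nothing and wait 5.0 h more

- given per volume of solution although it is solid: solid reagent
- the volume of additions can be left aside
- at the start none of the solid reagent is in solution

* product, in percent of the starting material first charged, at 5.0 h
* the remedy with the largest gain of product, or "none" below 2 percentage points (south-east / north-east / south / west / none)
* product present, in percent of the starting material first charged, after north-east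
* product present, in percent of the starting material first charged, after south

So between those readings that leftover did not shrink beyond their scatter. At 1.33 h, the beta flask read 50.6% of product and the theta flask 49.9%, so in these two runs the early rate told me nothing about where each one stopped. I therefore kept two amounts, the charge of solid reagent and the charge of starting material. Their ratio, the reagent ceiling 70.0%, is the product the flask can hold if each unit of product takes one unit of solid reagent. In the beta flask, control passes from rate to charge where product meets this ceiling. The beta plateau readings stood there within their scatter, and that was a real check, since readings and charges are different things. The theta flask's ceiling was higher, at 105%, and it read 98.3% of product with starting material at 0%. I reckoned 70.0% for the flask at 5.0 h, and I expected no gain from a remedy that adds no solid reagent.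

The forecast gave 69.7%, none as the best remedy, 69.7% after north-east and 69.7% after south, on this ground: “The stall is simply solid reagent exhaustion.” My ceiling stood slightly above its 69.7%.

The flask gave 70.0% and none as the best remedy, with 70.0% after north-east and 70.0% after south; each remedy gained 0 percentage points.

    catalyst intermediate C ⇌ free catalyst + product (K = 0.673 M, k = 0.818 min⁻¹)
    solid reagent ⇌ partner, rate k2*(cs2 - [partner]) while solid is left; crystals form when [partner] > cs2 (solubility = 0.100 M, k = 0.0820 min⁻¹)
    starting material + free catalyst → catalyst intermediate A (k = 6.24 L mol⁻¹ min⁻¹)
    catalyst intermediate B → by-product + catalyst intermediate C (k = 12.5 min⁻¹)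
    partner + catalyst intermediate A → catalyst intermediate B (k = 31.3 L mol⁻¹ min⁻¹)

The flask holds catalyst forms and a slow dissolving that 70.0% does not show, yet it ended at that figure. The falling level of solid reagent was the main reason: without it, the same run reached 99.0% against 70.0%, a difference that makes up 97% of what is missing. At 5.00 h, solid reagent, the limiting reagent, stood at 0%, and catalyst intermediate A held 100% of the catalyst, with partner at 0 M. With 0.35 M of solid reagent in a neighbouring flask, the ceiling comes to 42.2%; that flask gave 42.2% at 5.0 h.

(The readings stem from a simulated flask with constants of no real substance; the scatter is artificial.)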